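# Proposed synthesis of maackiaflavanone A (24) by enantioselective rhodium hydroacylation of an aryl enol ether

Flavanone numbering is used throughout: O1, C2, C3, C4, C4a, C5–C8, C8a for rings C and A; primed numbers for ring B, with C1' on C2.

## The problem

Maackiaflavanone A (24) is a (2S)-flavanone whose ring C joins two heavily oxygenated arenes. Ring A is a phloroglucinol in which every position differs (chelated 5-OH, 7-OMe, C8 prenyl, C6–H); ring B is a resorcinol with a free 2'-hydroxyl and a 2,2-dimethyl-2H-pyran fused linearly across C4'/C5'. Three tasks follow: the three ring A oxygens must be told apart and the prenyl group placed on C8 rather than C6, the linear and not the angular chromene must be built, and C2 must be set as S. C2 is the only stereocentre, so nothing in the molecule can direct it and a chiral catalyst has to. Once formed it is fragile: base opens ring C to the 2'-hydroxychalcone by retro-oxa-Michael reaction, and acid can ionise the benzylic C2–O1 bond with help from the ortho and para oxygens of ring B. The prenyl and chromene alkenes exclude hydrogenolysis, electrophilic reagents and hot strong acid. The feature that opens a non-classical route is the C4–C3–C2 array: C4 is a ketone bonded to C4a and to the C3 methylene, and C2 carries only H, O1 and ring B. C3–C4 and C2–H are therefore what addition of a ring A formyl C–H bond across an O1–C2=C3 enol ether would give, with O1 holding the alkene ortho to the aldehyde. In addition, C8 is para to O5, so the prenyl group can travel as an O5 ether that masks this phenol and be moved to carbon at the end.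

## Retrosynthesis

From 24 the 2'-O–CH2OCH3 bond is restored to give methoxymethyl ether 23. An acetal is chosen for O2' because it survives an aryllithium, a titanium carbene, fluoride and a rhodium hydride, and because it cannot migrate to an ortho-lithiated carbon as a silyl group would. The price is a final acidic step, which has to be short.

In 23 the C8–CH2 bond is cut and the prenyl group returned to O5, giving aryl prenyl ether 20. Direct C-prenylation of a 5-hydroxy-7-methoxyflavanone would not distinguish C6 from C8. Carrying a C-prenyl group from the start would require acylating the more hindered of two ortho hydroxyls. The Claisen–Cope relay from O5 can end only at C8. In 20 ring A has a free C8 and O5 is protected by the group that is needed later. The forward shift must run under a mild Lewis acid at moderate temperature so that C2 and the acetal are kept.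

The C3–C4 bond of 20 is cut, with the C2 hydrogen returned to C4, giving aldehyde 19, an aryl 1-arylvinyl ether. The usual cut at O1–C2 (oxa-Michael closure of a chalcone) relies on a reversible, base-mediated step that scrambles C2; this cut avoids it and removes ring C and the only stereocentre together, so 19 is achiral. Forward, a chiral cationic rhodium catalyst must add the formyl C–H across the enol ether with hydride to C2, on one face, faster than it decarbonylates. The prenyl ether is kept through this step because a trisubstituted alkene is a poor partner for a rhodium hydride.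

19 is taken back through benzylic alcohol 18 to triethylsilyl ether 17, and the C=CH2 bond of the enol ether is cut to the carbonyl of aryl ester 16. Ester methylenation is the most direct known entry to α-aryloxystyrenes and reduces the enol ether to the product of an ordinary esterification. The titanium carbene would attack an aldehyde first, so C4 must pass this stage masked. An acetal was set aside because its removal needs acid in the presence of the enol ether. A silyl ether is removed by fluoride and the alcohol re-oxidised by MnO2, and neither touches the enol ether.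

16 comes from aldehyde ester 15 by hydrosilylation, and the ester C–O bond of 15 is cut to acid 9 (activated as chloride 14) and phenol 13. Hydrosilylation is preferred to hydride reduction because it never frees a benzylic alkoxide, which would take the aroyl group from the neighbouring phenol oxygen. This cut halves the molecule: 13 holds ring A and C4, 9 holds ring B, C2 and, after methylenation, C3.

13 is cut at O–CH2 to 2,6-dihydroxy-4-methoxybenzaldehyde 11 and prenyl bromide 12, and 11 at O–CH3 to 2,4,6-trihydroxybenzaldehyde 10. The formyl group (the future C4) separates the non-chelated 4-hydroxyl from the two chelated ones. Because 11 is symmetric, monoalkylation cannot give regioisomers.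

Acid 9 is cut at C6–CO2H to bromide 7 by way of aryllithium 8. The alkene of 7 is taken back through mesylate 6 and alcohol 5 to chromanone 4, the acetal of 4 to phenol 3, and 3 to 4-bromoresorcinol 1 and 3-methylbut-2-enoic acid 2 by cutting the aryl–acyl and O–C(CH3)2 bonds. The bromine secures the linear fusion and marks the carbon that will carry C2. Annulation of a 2,4-dihydroxybenzoate with an enal or a propargyl ether would favour the angular chromene.

## Roads not taken

Alternative 1: The cut runs through O1–C8a and C4–C4a. Ring A is reduced to an aryne released by fluoride from silylaryl triflate A2, and C2–C3–C4 with ring B comes from cinnamic acid A3. The carboxylate of A3 adds to the aryne carbon next to the prenyl group, the aryl anion arises next to the methoxy group and attacks the ester carbonyl, and collapse of the adduct gives 2'-hydroxychalcone A1.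
- Merits: two bonds form in one convergent step, the C8 prenyl group is in place from the outset, and the electronic bias of the flanking methoxy group points the right way.
- Weak points: A2 is a pentasubstituted arene whose regio-defined synthesis is likely to cost more steps than the whole ring A sequence used here, and the prenyl group flanks the carbon that must accept the carboxylate. A1 has no stereocentre, so C2 would have to be set by an enantioselective oxa-Michael closure of an unactivated 2'-hydroxychalcone, which is reversible and not reliably selective. The 6'-methyl ether of A1 must then be cleaved by a Lewis acid next to an acetal, a prenyl group and a chromene.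
- Comparison: this road is more convergent and needs no sigmatropic relocation. The chosen plan sets C2 in the ring-forming step under neutral conditions, never passes through the chalcone, and carries O5 in a form that needs no separate deprotection.

Alternative 2: Both O1–C2 and C3–C4 are cut, giving salicylaldehyde A5, trimethyl orthoformate A7 and styrene A6. A confined chiral imidodiphosphorimidate acid condenses A5 with A7 to an oxocarbenium ion (a 4-methoxy ortho-quinone methide) paired with the chiral anion. A6 captures it, forming C3–C4 and O1–C2, to give the 2,4-cis flavan A4.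
- Merits: three simple components, two bonds and C2 set in one catalytic step, and a reaction class (ortho-quinone methides with styrenes under strong chiral acids) that is better precedented than the key step chosen here. The C8 prenyl group is again present from the start.
- Weak points: the medium is a strong Brønsted acid. The ortho prenyl alkene of A5 can trap the cation intramolecularly, the chromene alkene of A6 is a second styrene that competes as the 2π partner, and the electron-rich A6 is prone to cationic oligomerisation. A4 has C4 at the wrong oxidation level; converting the 4-methoxy group into the ketone next to two oxidisable alkenes, cleaving the 5-methyl ether selectively and removing the silyl group add at least three steps, each a risk to C2.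
- Comparison: on precedent for the stereo-defining event this road is ahead. The chosen plan delivers C4 as the ketone directly, uses no acid until the last step, and needs no demethylation.

Alternative 3: Ring A is made last by cutting C4a–C5 and C8–C8a. The (2S)-5-sulfinyl-2,3-dihydropyran-4-one A9 reacts on heating with the 1,3-dioxygenated diene A10, whose terminus carries the prenyl group. Loss of the sulfinyl group and of an alcohol aromatises ring A and gives A8, which is identical with 23.
- Merits: the diene encodes the whole ring A pattern, so no phenols need to be differentiated and no prenyl shift is needed. C2 is set early by a well-developed asymmetric hetero-Diels–Alder reaction. The product is one deprotection from 24.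
- Weak points: A10 is a hydrolytically sensitive ketene acetal of defined geometry whose reacting terminus is substituted, which slows bond formation at C8–C8a. The β-carbon of A9 carries O1, so A9 is a poor, vinylogous-ester dienophile that needs heat. The aromatisation releases a sulfenic acid and an alcohol in a molecule whose C2–O1 bond is ionisable. Making A9 requires α-sulfenylation and oxidation of a dihydropyranone that itself can ring-open.
- Comparison: this road is at least equal in step economy after the key step and stronger in precedent for the stereocentre. The chosen plan sets against it building blocks that come in a few robust steps from cheap phenols, no fragile diene, and a single uncertain step for which a known replacement exists.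

Key step: step 13

Remark: the sense of induction of the rhodium catalyst cannot be predicted with confidence. The ligand enantiomer that gives the 2S product would be chosen by a pilot run.

## Route

Step 1
Reactants: 1 4-bromoresorcinol; 2 3-methylbut-2-enoic acid
Product: 3 6-bromo-7-hydroxy-2,2-dimethylchroman-4-one
Conditions: MeSO3H, P2O5, 70 °C
Reagents that add atoms: none
Why: Friedel–Crafts acylation at the only position para to one hydroxyl and ortho to the other, then intramolecular oxa-Michael addition of the ortho hydroxyl to the enone, should close the chromanone with bromine at C6 (linear pattern).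

Step 2
Reactants: 3 6-bromo-7-hydroxy-2,2-dimethylchroman-4-one
Product: 4 6-bromo-7-(methoxymethoxy)-2,2-dimethylchroman-4-one
Conditions: MOMCl, i-Pr2NEt, CH2Cl2, 0 °C to rt
Reagents that add atoms: chloromethyl methyl ether, COCCl
Why: O-alkylation of an acidic phenol (para to the ketone) with an α-chloro ether; standard acetal protection.

Step 3
Reactants: 4 6-bromo-7-(methoxymethoxy)-2,2-dimethylchroman-4-one
Product: 5 (±)-6-bromo-7-(methoxymethoxy)-2,2-dimethylchroman-4-ol
Conditions: NaBH4, MeOH, 0 °C
Reagents that add atoms: none
Why: borohydride reduction of an aryl ketone; aryl bromide and acetal are inert, and the new stereocentre is removed in step 4.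

Step 4
Reactants: 5 (±)-6-bromo-7-(methoxymethoxy)-2,2-dimethylchroman-4-ol
Product: 7 6-bromo-7-(methoxymethoxy)-2,2-dimethyl-2H-chromene, via chroman-4-yl mesylate 6 (not isolated)
Conditions: MsCl, Et3N, CH2Cl2, 0 °C to rt
Reagents that add atoms: none
Why: sulfonylation then elimination; the benzylic mesylate is activated by the para acetal oxygen and the ortho ring oxygen and should eliminate in the flask to the conjugated chromene without the acid that would endanger the acetal.

Step 5
Reactants: 7 6-bromo-7-(methoxymethoxy)-2,2-dimethyl-2H-chromene
Product: 9 7-(methoxymethoxy)-2,2-dimethyl-2H-chromene-6-carboxylic acid, via aryllithium 8 (not isolated)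
Conditions: n-BuLi, THF, −78 °C; CO2; then 1 M HCl to pH 3, 0 °C
Reagents that add atoms: carbon dioxide, O=C=O
Why: bromine–lithium exchange is faster than ortho-metalation at −78 °C and the ortho acetal oxygen stabilises the aryllithium; carboxylation and a brief cold acidification give the acid.

Step 6
Reactants: 10 2,4,6-trihydroxybenzaldehyde
Product: 11 2,6-dihydroxy-4-methoxybenzaldehyde
Conditions: MeI (1.05 equiv), Li2CO3, DMF, 40 °C
Reagents that add atoms: iodomethane, CI
Why: Williamson etherification; the 4-hydroxyl is the most acidic and the only one not hydrogen-bonded to the formyl group, so a weak base should form and alkylate only its phenoxide.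

Step 7
Reactants: 11 2,6-dihydroxy-4-methoxybenzaldehyde; 12 prenyl bromide
Product: 13 2-hydroxy-4-methoxy-6-(3-methylbut-2-enyloxy)benzaldehyde
Conditions: K2CO3, acetone, 50 °C
Reagents that add atoms: none
Why: Williamson etherification of a symmetric diol; after the first alkylation the remaining hydroxyl is locked in a hydrogen bond to the formyl group, so monoalkylation should prevail, and carbonate in acetone favours O- over C-prenylation.

Step 8
Reactants: 9 7-(methoxymethoxy)-2,2-dimethyl-2H-chromene-6-carboxylic acid; 13 2-hydroxy-4-methoxy-6-(3-methylbut-2-enyloxy)benzaldehyde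
Product: 15 2-formyl-5-methoxy-3-(3-methylbut-2-enyloxy)phenyl 7-(methoxymethoxy)-2,2-dimethyl-2H-chromene-6-carboxylate, via acid chloride 14 (not isolated)
Conditions: 9, 1-chloro-N,N,2-trimethylprop-1-en-1-amine, CH2Cl2, 0 °C; then 13, Et3N, DMAP (cat.), 0 °C to rt
Reagents that add atoms: none
Why: the α-chloroenamine converts the acid into its chloride without releasing HCl, which spares the acetal; DMAP-catalysed acylation of the chelated phenol then gives the aryl ester.

Step 9
Reactants: 15 2-formyl-5-methoxy-3-(3-methylbut-2-enyloxy)phenyl 7-(methoxymethoxy)-2,2-dimethyl-2H-chromene-6-carboxylate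
Product: 16 5-methoxy-3-(3-methylbut-2-enyloxy)-2-[(triethylsilyloxy)methyl]phenyl 7-(methoxymethoxy)-2,2-dimethyl-2H-chromene-6-carboxylate
Conditions: Et3SiH, RhCl(PPh3)3 (1 mol%), toluene, 50 °C
Reagents that add atoms: triethylsilane, CC[SiH](CC)CC
Why: rhodium-catalysed carbonyl hydrosilylation puts silicon on oxygen without a free alkoxide, so the neighbouring aroyl group cannot migrate to the benzylic oxygen as it would after borohydride reduction; the ester and the trisubstituted and chromene alkenes react much more slowly than the aldehyde.

Step 10
Reactants: 16 5-methoxy-3-(3-methylbut-2-enyloxy)-2-[(triethylsilyloxy)methyl]phenyl 7-(methoxymethoxy)-2,2-dimethyl-2H-chromene-6-carboxylate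
Product: 17 6-{1-[5-methoxy-3-(3-methylbut-2-enyloxy)-2-(triethylsilyloxymethyl)phenoxy]ethenyl}-7-(methoxymethoxy)-2,2-dimethyl-2H-chromene
Conditions: Cp2TiMe2 (3 equiv), toluene/THF, 70 °C, dark; filtration through basic alumina
Reagents that add atoms: dimethyltitanocene, [CH3-].[CH3-].[cH-]1cccc1.[cH-]1cccc1.[Ti+4]
Why: Petasis methylenation; thermally formed Cp2Ti=CH2 adds to the ester carbonyl and the oxatitanacyclobutane collapses to the enol ether, a conversion well known for aryl benzoates and compatible with silyl ether, acetal and alkenes.

Step 11
Reactants: 17 6-{1-[5-methoxy-3-(3-methylbut-2-enyloxy)-2-(triethylsilyloxymethyl)phenoxy]ethenyl}-7-(methoxymethoxy)-2,2-dimethyl-2H-chromene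
Product: 18 [4-methoxy-2-{1-[7-(methoxymethoxy)-2,2-dimethyl-2H-chromen-6-yl]ethenyloxy}-6-(3-methylbut-2-enyloxy)phenyl]methanol
Conditions: Bu4NF, THF, 0 °C; aq. NH4Cl
Reagents that add atoms: none
Why: fluoride cleavage of a primary silyl ether in a basic medium, in which the enol ether and the ionisable benzylic alcohol are safe; 18 is used at once and kept from acid.

Step 12
Reactants: 18 [4-methoxy-2-{1-[7-(methoxymethoxy)-2,2-dimethyl-2H-chromen-6-yl]ethenyloxy}-6-(3-methylbut-2-enyloxy)phenyl]methanol
Product: 19 4-methoxy-2-{1-[7-(methoxymethoxy)-2,2-dimethyl-2H-chromen-6-yl]ethenyloxy}-6-(3-methylbut-2-enyloxy)benzaldehyde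
Conditions: MnO2, CH2Cl2, rt
Reagents that add atoms: none
Why: MnO2 oxidation of an electron-rich benzylic alcohol under neutral, heterogeneous conditions; enol ether, prenyl ether and chromene are not oxidised.

Step 13
Reactants: 19 4-methoxy-2-{1-[7-(methoxymethoxy)-2,2-dimethyl-2H-chromen-6-yl]ethenyloxy}-6-(3-methylbut-2-enyloxy)benzaldehyde
Product: 20 (2S)-7-methoxy-2-[7-(methoxymethoxy)-2,2-dimethyl-2H-chromen-6-yl]-5-(3-methylbut-2-enyloxy)chroman-4-one
Conditions: [Rh(cod)2]BF4 (5 mol%), enantiopure DTBM-SEGPHOS (5.5 mol%), 2,6-di-tert-butylpyridine (10 mol%), ClCH2CH2Cl, 50 °C, degassed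
Reagents that add atoms: none
Why: Proposed new method: oxidative addition of the formyl C–H bond of 19 to the cationic monovalent rhodium bisphosphine fragment should give an acyl hydride of trivalent rhodium that O1 holds next to the 1-arylvinyl ether and that the O5 ether oxygen, as a hemilabile donor, shields from decarbonylation. The alkene then inserts into Rh–H with hydride going to the oxygen- and aryl-bearing carbon C2, and reductive elimination from the seven-membered acyl alkyl rhodacycle forms C3–C4. The closest known reaction types are the enantioselective rhodium-catalysed hydroacylations of 2-(1-substituted vinyl)benzaldehydes to 3-substituted indanones and of ether- or sulfide-tethered alkenals, and the carbene-catalysed hydroacylation of 2-allyloxybenzaldehydes to chroman-4-ones; an aryl enol ether as acceptor has not been shown. Ring C closes in a formal 6-endo-trig mode. C2 is set in the hydride insertion, where the C2-symmetric bisphosphine decides which face of the O1-bound enol ether faces Rh–H; the ligand antipode is chosen to give 2S. The step needs hydride to go to C2 and not to the CH2 terminus (which would end in a 2-aryl-2-methylbenzofuran-3-one): rhodium prefers the primary alkyl, and a tertiary benzylic alkyl rhodium would have to form a quaternary centre on reductive elimination. The 1,1-disubstituted enol ether cannot isomerise, the trisubstituted prenyl and the chromene alkenes insert into Rh–H far more slowly, and the neutral medium with a hindered base spares the acetal and the new C2–O1 bond.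

Step 14
Reactants: 20 (2S)-7-methoxy-2-[7-(methoxymethoxy)-2,2-dimethyl-2H-chromen-6-yl]-5-(3-methylbut-2-enyloxy)chroman-4-one
Product: 23 (2S)-5-hydroxy-7-methoxy-2-[7-(methoxymethoxy)-2,2-dimethyl-2H-chromen-6-yl]-8-(3-methylbut-2-enyl)chroman-4-one, via ortho-Claisen dienone 21 (not isolated), via para-Cope dienone 22 (not isolated)
Conditions: Eu(fod)3 (10 mol%), CHCl3, 60 °C
Reagents that add atoms: none
Why: para-Claisen–Cope rearrangement; europium chelated between C4=O and O5 accelerates the Claisen shift to C6, the reverse-prenyl dienone undergoes Cope shift to C8 (para to O5) and tautomerises, a sequence established for 5-O-prenylflavanones. The mild Lewis acid and moderate temperature are chosen to keep C2 and the acetal.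

Step 15
Reactants: 23 (2S)-5-hydroxy-7-methoxy-2-[7-(methoxymethoxy)-2,2-dimethyl-2H-chromen-6-yl]-8-(3-methylbut-2-enyl)chroman-4-one
Product: 24 maackiaflavanone A
Conditions: 3 M aq. HCl, MeOH, 40 °C, stopped at full conversion
Reagents that add atoms: none
Why: acid-catalysed acetal exchange frees the 2'-hydroxyl; the prenyl group is flanked by O1 and OMe and the chromene alkene is para to O2', so neither has a free ortho hydroxyl to cyclise onto, and short exposure limits ionisation at C2.

## Compound list

1 | 4-bromoresorcinol | Oc1ccc(Br)c(O)c1 | starting material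
2 | 3-methylbut-2-enoic acid | CC(C)=CC(=O)O | starting material
3 | 6-bromo-7-hydroxy-2,2-dimethylchroman-4-one | CC1(C)CC(=O)c2cc(Br)c(O)cc2O1 | intermediate
4 | 6-bromo-7-(methoxymethoxy)-2,2-dimethylchroman-4-one | CC1(C)CC(=O)c2cc(Br)c(OCOC)cc2O1 | intermediate
5 | (±)-6-bromo-7-(methoxymethoxy)-2,2-dimethylchroman-4-ol | CC1(C)CC(O)c2cc(Br)c(OCOC)cc2O1 | intermediate
6 | (±)-6-bromo-7-(methoxymethoxy)-2,2-dimethylchroman-4-yl methanesulfonate | CC1(C)CC(OS(C)(=O)=O)c2cc(Br)c(OCOC)cc2O1 | intermediate (not isolated)
7 | 6-bromo-7-(methoxymethoxy)-2,2-dimethyl-2H-chromene | CC1(C)C=Cc2cc(Br)c(OCOC)cc2O1 | intermediate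
8 | [7-(methoxymethoxy)-2,2-dimethyl-2H-chromen-6-yl]lithium | CC1(C)C=Cc2cc([Li])c(OCOC)cc2O1 | intermediate (not isolated)
9 | 7-(methoxymethoxy)-2,2-dimethyl-2H-chromene-6-carboxylic acid | CC1(C)C=Cc2cc(C(=O)O)c(OCOC)cc2O1 | intermediate
10 | 2,4,6-trihydroxybenzaldehyde | O=Cc1c(O)cc(O)cc1O | starting material
11 | 2,6-dihydroxy-4-methoxybenzaldehyde | COc1cc(O)c(C=O)c(O)c1 | intermediate
12 | prenyl bromide (1-bromo-3-methylbut-2-ene) | CC(C)=CCBr | starting material
13 | 2-hydroxy-4-methoxy-6-(3-methylbut-2-enyloxy)benzaldehyde | COc1cc(O)c(C=O)c(OCC=C(C)C)c1 | intermediate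
14 | 7-(methoxymethoxy)-2,2-dimethyl-2H-chromene-6-carbonyl chloride | CC1(C)C=Cc2cc(C(Cl)=O)c(OCOC)cc2O1 | intermediate (not isolated)
15 | 2-formyl-5-methoxy-3-(3-methylbut-2-enyloxy)phenyl 7-(methoxymethoxy)-2,2-dimethyl-2H-chromene-6-carboxylate | COc1cc(OCC=C(C)C)c(C=O)c(OC(=O)c2cc3c(cc2OCOC)OC(C)(C)C=C3)c1 | intermediate
16 | 5-methoxy-3-(3-methylbut-2-enyloxy)-2-[(triethylsilyloxy)methyl]phenyl 7-(methoxymethoxy)-2,2-dimethyl-2H-chromene-6-carboxylate | COc1cc(OCC=C(C)C)c(CO[Si](CC)(CC)CC)c(OC(=O)c2cc3c(cc2OCOC)OC(C)(C)C=C3)c1 | intermediate
17 | 6-{1-[5-methoxy-3-(3-methylbut-2-enyloxy)-2-(triethylsilyloxymethyl)phenoxy]ethenyl}-7-(methoxymethoxy)-2,2-dimethyl-2H-chromene | COc1cc(OCC=C(C)C)c(CO[Si](CC)(CC)CC)c(OC(=C)c2cc3c(cc2OCOC)OC(C)(C)C=C3)c1 | intermediate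
18 | [4-methoxy-2-{1-[7-(methoxymethoxy)-2,2-dimethyl-2H-chromen-6-yl]ethenyloxy}-6-(3-methylbut-2-enyloxy)phenyl]methanol | COc1cc(OCC=C(C)C)c(CO)c(OC(=C)c2cc3c(cc2OCOC)OC(C)(C)C=C3)c1 | intermediate
19 | 4-methoxy-2-{1-[7-(methoxymethoxy)-2,2-dimethyl-2H-chromen-6-yl]ethenyloxy}-6-(3-methylbut-2-enyloxy)benzaldehyde | COc1cc(OCC=C(C)C)c(C=O)c(OC(=C)c2cc3c(cc2OCOC)OC(C)(C)C=C3)c1 | intermediate
20 | (2S)-7-methoxy-2-[7-(methoxymethoxy)-2,2-dimethyl-2H-chromen-6-yl]-5-(3-methylbut-2-enyloxy)chroman-4-one | COc1cc(OCC=C(C)C)c2c(c1)O[C@H](c1cc3c(cc1OCOC)OC(C)(C)C=C3)CC2=O | intermediate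
21 | (2S)-7-methoxy-2-[7-(methoxymethoxy)-2,2-dimethyl-2H-chromen-6-yl]-6-(2-methylbut-3-en-2-yl)-2,3-dihydrochromene-4,5(6H)-dione (C6 epimers) | COC1=CC2=C(C(=O)C[C@@H](c3cc4c(cc3OCOC)OC(C)(C)C=C4)O2)C(=O)C1C(C)(C)C=C | intermediate (not isolated)
22 | (2S)-7-methoxy-2-[7-(methoxymethoxy)-2,2-dimethyl-2H-chromen-6-yl]-8-(3-methylbut-2-enyl)-2,3-dihydrochromene-4,5(8H)-dione (C8 epimers) | COC1=CC(=O)C2=C(O[C@H](c3cc4c(cc3OCOC)OC(C)(C)C=C4)CC2=O)C1CC=C(C)C | intermediate (not isolated)
23 | (2S)-5-hydroxy-7-methoxy-2-[7-(methoxymethoxy)-2,2-dimethyl-2H-chromen-6-yl]-8-(3-methylbut-2-enyl)chroman-4-one | COc1cc(O)c2c(c1CC=C(C)C)O[C@H](c1cc3c(cc1OCOC)OC(C)(C)C=C3)CC2=O | intermediate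
24 | maackiaflavanone A, (2S)-5-hydroxy-2-(7-hydroxy-2,2-dimethyl-2H-chromen-6-yl)-7-methoxy-8-(3-methylbut-2-enyl)chroman-4-one | COc1cc(O)c2c(c1CC=C(C)C)O[C@H](c1cc3c(cc1O)OC(C)(C)C=C3)CC2=O | target

## Step count and risks

Total: 15 steps. Longest linear sequence: 13 steps (steps 1–5, then 8–15); the ring A branch (steps 6–7) joins at step 8.

**Step 13 (key step, proposed new method).** The acyl rhodium hydride may lose CO before the hindered, electron-rich enol ether inserts. Hydride may be delivered to the CH2 terminus, leading to five-ring closure. The cationic metal or traces of acid may trigger a Prins-type attack of the enol ether on the aldehyde or hydrolysis of the enol ether. Facial selectivity may be poor because the substrate has ortho substituents on both arenes.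

Fallback by known chemistry, enantioselective 1,4-arylation of a chromone:
- From 7: bromine–lithium exchange and quench with B(OiPr)3 would give [7-(methoxymethoxy)-2,2-dimethyl-2H-chromen-6-yl]boronic acid F1.
- From 13: addition of excess ethynylmagnesium bromide would give 1-[2-hydroxy-4-methoxy-6-(3-methylbut-2-enyloxy)phenyl]prop-2-yn-1-ol F2, used crude. MnO2 would oxidise it to 1-[2-hydroxy-4-methoxy-6-(3-methylbut-2-enyloxy)phenyl]prop-2-yn-1-one F3. Base-mediated 6-endo oxa-Michael closure would give 7-methoxy-5-(3-methylbut-2-enyloxy)chromen-4-one F4.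
- Rhodium-catalysed asymmetric conjugate addition of F1 to F4 ([Rh(OH)(cod)]2 with a chiral biaryl bisphosphine, aqueous organic solvent) would return to the route at 20. The ortho substituent of F1 and the electron-rich acceptor are the limits of this fallback.

**Step 14.** The Cope stage may stall, so that tautomerisation of the first dienone leaves the reverse-prenyl group on C6. The Lewis acid may also open ring C reversibly and erode the configuration at C2. Fallback, moving the shift ahead of ring closure: aldehyde 19, in which the formyl group and O-prenyl ether offer the same chelation site, would be treated with Eu(fod)3 before any stereocentre exists. This would give 6-hydroxy-4-methoxy-2-{1-[7-(methoxymethoxy)-2,2-dimethyl-2H-chromen-6-yl]ethenyloxy}-3-(3-methylbut-2-enyl)benzaldehyde F5. Hydroacylation of F5 under the conditions of step 13 would return to the route at 23. The free ortho hydroxyl of F5 is the classical chelating group for rhodium acyl hydrides, but the fallback depends on step 13 working on a more hindered enol ether.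

**Step 9.** Addition to the doubly ortho-substituted, electron-rich aldehyde may be slow, so that decarbonylation by rhodium or hydrosilylation of the chromene alkene competes. Fallback, installing the silyl ether by intramolecular transfer before acylation:
- 13 would be silylated (TBSCl, imidazole) to 2-(tert-butyldimethylsilyloxy)-4-methoxy-6-(3-methylbut-2-enyloxy)benzaldehyde F6.
- NaBH4 reduction, with the 1,5 O-to-O silyl shift that the resulting alkoxide undergoes towards the more stable phenoxide, would give 2-[(tert-butyldimethylsilyloxy)methyl]-5-methoxy-3-(3-methylbut-2-enyloxy)phenol F7.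
- Acylation with chloride 14 would give 2-[(tert-butyldimethylsilyloxy)methyl]-5-methoxy-3-(3-methylbut-2-enyloxy)phenyl 7-(methoxymethoxy)-2,2-dimethyl-2H-chromene-6-carboxylate F8.
- Methylenation as in step 10 would give 6-{1-[2-(tert-butyldimethylsilyloxymethyl)-5-methoxy-3-(3-methylbut-2-enyloxy)phenoxy]ethenyl}-7-(methoxymethoxy)-2,2-dimethyl-2H-chromene F9.
- Bu4NF would return to the route at 18.

**Step 15.** Acid may ionise the C2–O1 bond, which the ortho and para oxygens of ring B assist, and so erode the configuration, or may add methanol or HCl to the prenyl or chromene alkene. Fallback, exchange of the acetal for a silyl ether without Brønsted acid: 23 would be treated with trimethylsilyl triflate and 2,2'-bipyridyl in CH2Cl2 at 0 °C, which transfers the methoxymethyl group to the pyridine nitrogen and should leave (2S)-2-[2,2-dimethyl-7-(trimethylsilyloxy)-2H-chromen-6-yl]-5-hydroxy-7-methoxy-8-(3-methylbut-2-enyl)chroman-4-one F10. Water at neutral pH would return to the route at 24.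

**Step 6.** Methylation may not stop at one group or may also take place at a chelated hydroxyl, which would leave a mixture of ethers to separate. Fallback, selectivity by chelation-controlled cleavage instead of selective alkylation: 10 would be exhaustively methylated (Me2SO4, K2CO3) to 2,4,6-trimethoxybenzaldehyde F11. Excess AlCl3 would then cleave the two ortho methyl ethers, which can chelate to the formyl oxygen, and spare the para ether, returning to the route at 11.

## Further compounds

F1 | step 13 | [7-(methoxymethoxy)-2,2-dimethyl-2H-chromen-6-yl]boronic acid | CC1(C)C=Cc2cc(B(O)O)c(OCOC)cc2O1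
F2 | step 13 | (±)-1-[2-hydroxy-4-methoxy-6-(3-methylbut-2-enyloxy)phenyl]prop-2-yn-1-ol | COc1cc(O)c(C(O)C#C)c(OCC=C(C)C)c1
F3 | step 13 | 1-[2-hydroxy-4-methoxy-6-(3-methylbut-2-enyloxy)phenyl]prop-2-yn-1-one | COc1cc(O)c(C(=O)C#C)c(OCC=C(C)C)c1
F4 | step 13 | 7-methoxy-5-(3-methylbut-2-enyloxy)chromen-4-one | COc1cc(OCC=C(C)C)c2c(c1)OC=CC2=O
F5 | step 14 | 6-hydroxy-4-methoxy-2-{1-[7-(methoxymethoxy)-2,2-dimethyl-2H-chromen-6-yl]ethenyloxy}-3-(3-methylbut-2-enyl)benzaldehyde | COc1cc(O)c(C=O)c(OC(=C)c2cc3c(cc2OCOC)OC(C)(C)C=C3)c1CC=C(C)C
F6 | step 9 | 2-(tert-butyldimethylsilyloxy)-4-methoxy-6-(3-methylbut-2-enyloxy)benzaldehyde | COc1cc(O[Si](C)(C)C(C)(C)C)c(C=O)c(OCC=C(C)C)c1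
F7 | step 9 | 2-[(tert-butyldimethylsilyloxy)methyl]-5-methoxy-3-(3-methylbut-2-enyloxy)phenol | COc1cc(O)c(CO[Si](C)(C)C(C)(C)C)c(OCC=C(C)C)c1
F8 | step 9 | 2-[(tert-butyldimethylsilyloxy)methyl]-5-methoxy-3-(3-methylbut-2-enyloxy)phenyl 7-(methoxymethoxy)-2,2-dimethyl-2H-chromene-6-carboxylate | COc1cc(OCC=C(C)C)c(CO[Si](C)(C)C(C)(C)C)c(OC(=O)c2cc3c(cc2OCOC)OC(C)(C)C=C3)c1
F9 | step 9 | 6-{1-[2-(tert-butyldimethylsilyloxymethyl)-5-methoxy-3-(3-methylbut-2-enyloxy)phenoxy]ethenyl}-7-(methoxymethoxy)-2,2-dimethyl-2H-chromene | COc1cc(OCC=C(C)C)c(CO[Si](C)(C)C(C)(C)C)c(OC(=C)c2cc3c(cc2OCOC)OC(C)(C)C=C3)c1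
F10 | step 15 | (2S)-2-[2,2-dimethyl-7-(trimethylsilyloxy)-2H-chromen-6-yl]-5-hydroxy-7-methoxy-8-(3-methylbut-2-enyl)chroman-4-one | COc1cc(O)c2c(c1CC=C(C)C)O[C@H](c1cc3c(cc1O[Si](C)(C)C)OC(C)(C)C=C3)CC2=O
F11 | step 6 | 2,4,6-trimethoxybenzaldehyde | COc1cc(OC)c(C=O)c(OC)c1
A1 | alternative 1 | (E)-2'-hydroxy-4',6'-dimethoxy-3'-prenylchalcone with the 7-(methoxymethoxy)-2,2-dimethyl-2H-chromen-6-yl ring B | COc1cc(OC)c(C(=O)/C=C/c2cc3c(cc2OCOC)OC(C)(C)C=C3)c(O)c1CC=C(C)C
A2 | alternative 1 | 3,5-dimethoxy-6-(3-methylbut-2-enyl)-2-(trimethylsilyl)phenyl trifluoromethanesulfonate | COc1cc(OC)c([Si](C)(C)C)c(OS(=O)(=O)C(F)(F)F)c1CC=C(C)C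
A3 | alternative 1 | (E)-3-[7-(methoxymethoxy)-2,2-dimethyl-2H-chromen-6-yl]prop-2-enoic acid | OC(=O)/C=C/c1cc2c(cc1OCOC)OC(C)(C)C=C2
A4 | alternative 2 | (2S)-2,4-cis-2-[7-(tert-butyldimethylsilyloxy)-2,2-dimethyl-2H-chromen-6-yl]-4,5,7-trimethoxy-8-(3-methylbut-2-enyl)chroman | COc1cc(OC)c2c(c1CC=C(C)C)O[C@H](c1cc3c(cc1O[Si](C)(C)C(C)(C)C)OC(C)(C)C=C3)C[C@@H]2OC
A5 | alternative 2 | 2-hydroxy-4,6-dimethoxy-3-(3-methylbut-2-enyl)benzaldehyde | COc1cc(OC)c(C=O)c(O)c1CC=C(C)C
A6 | alternative 2 | 7-(tert-butyldimethylsilyloxy)-6-ethenyl-2,2-dimethyl-2H-chromene | C=Cc1cc2c(cc1O[Si](C)(C)C(C)(C)C)OC(C)(C)C=C2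
A7 | alternative 2 | trimethyl orthoformate | COC(OC)OC
A8 | alternative 3 | (2S)-5-hydroxy-7-methoxy-2-[7-(methoxymethoxy)-2,2-dimethyl-2H-chromen-6-yl]-8-(3-methylbut-2-enyl)chroman-4-one (identical with 23) | COc1cc(O)c2c(c1CC=C(C)C)O[C@H](c1cc3c(cc1OCOC)OC(C)(C)C=C3)CC2=O
A9 | alternative 3 | (2S)-2-[7-(methoxymethoxy)-2,2-dimethyl-2H-chromen-6-yl]-5-(phenylsulfinyl)-2,3-dihydropyran-4-one | O=C1C[C@@H](c2cc3c(cc2OCOC)OC(C)(C)C=C3)OC=C1S(=O)c1ccccc1
A10 | alternative 3 | 1,3-dimethoxy-7-methyl-1-(trimethylsilyloxy)octa-1,3,6-triene | COC(O[Si](C)(C)C)=CC(OC)=CCC=C(C)C
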